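**Plan**
- Retrosynthesis removes the two isovalerates and C13=C14 (olefination of a C13 methyl ketone), then cuts C8=C9 of ring B (reductive coupling of a C8/C9 diketone), C6–C7 (2-methylallyl addition to the C6 lactone carbonyl) and C9–C11 (acetylide addition to the C9 aldehyde).
- This leaves a cis-fused ring A lactone aldehyde, which is cut at C4–C5 and C1–C10 by an intramolecular Diels–Alder transform to an open-chain dienyl ester made from two five-carbon pieces.
- The feature that allows this: C19 (the CH2OH carbon on C4), C6 (on C5) and the C10 methyl all sit on the β face of ring A, so a C19–O–C6(=O) ester can tether a C1–C4 diene to a C5=C10 dienophile.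
- Forward, ring A and the γ-lactone form together in the cycloaddition; the C9 side chain, the ring A epoxide and the C7/C8/C17 unit are then added; ring B closes last by titanium coupling.
- C4, C5 and C10 come from the Z-diene, the E-dienophile, the short tether and a chiral boron catalyst; C3 and C6 come from hydride addition to the 3,6-diketone of the trans-decalin; the 13E alkene comes from the phosphonate olefination.

Key step: step 7

Assumption: the enantioface rule known for 2-substituted acroleins bound to N-protonated oxazaborolidines (s-trans enal, formyl C–H···O contact) is taken to hold for enal 10. Under it the (S)-prolinol catalyst would open the Re face of C10, so the (R)-configured catalyst is specified; should the sense prove reversed, the antipodal catalyst is used with no other change.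

Conventions: labdane numbering throughout (C1–C10 decalin, C11–C16 side chain, C17 on C8, C18 and C19 on C4, C20 on C10). β is the ring A face that carries the C10 methyl. Compounds 15–19 are mixtures at C9, 17 at the hemiketal carbon and 18–27 at C6; these centres are removed or reset later.

**Route**

Step 1
Reactants: 1 acrolein; 2 ethyl 2-[bis(2,2,2-trifluoroethoxy)phosphoryl]propanoate
Product: 4 ethyl (2Z)-2-methylpenta-2,4-dienoate, via potassium phosphonate carbanion 3 (not isolated)
Conditions: KN(SiMe3)2, 18-crown-6, THF, −78 °C; then 1, −78 °C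
Reagents that add atoms: none
Why: Still–Gennari olefination: with the electron-poor bis(trifluoroethyl) phosphonate and a dissociated potassium counter-ion the kinetic adduct eliminates before it equilibrates, so the ester should end up cis to the vinyl group (2Z).

Step 2
Reactants: 4 ethyl (2Z)-2-methylpenta-2,4-dienoate
Product: 5 (2Z)-2-methylpenta-2,4-dien-1-ol
Conditions: i-Bu2AlH (2.2 equiv), Et2O, −78 → 0 °C; aq. KNaC4H4O6
Reagents that add atoms: none
Why: 1,2-reduction of a conjugated ester by i-Bu2AlH should give the allylic alcohol and leave the diene and its Z geometry untouched.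

Step 3
Reactants: 6 ethyl (2E)-3-methyl-4-oxobut-2-enoate
Product: 7 ethyl (2E)-4,4-dimethoxy-3-methylbut-2-enoate
Conditions: HC(OMe)3, MeOH, p-TsOH·H2O (cat.), 20 °C
Reagents that add atoms: trimethyl orthoformate, COC(OC)OC; methanol, CO
Why: acid-catalysed acetalisation driven by the orthoformate masks the aldehyde for the basic hydrolysis that follows and should not disturb the E alkene.

Step 4
Reactants: 7 ethyl (2E)-4,4-dimethoxy-3-methylbut-2-enoate
Product: 8 (2E)-4,4-dimethoxy-3-methylbut-2-enoic acid
Conditions: LiOH, THF/H2O, 0 → 20 °C; then 1 M HCl to pH 4, 0 °C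
Reagents that add atoms: lithium hydroxide, [Li+].[OH-]
Why: saponification of the ethyl ester, to which the acetal is inert, followed by a brief cold acidification that the acetal should survive.

Step 5
Reactants: 8 (2E)-4,4-dimethoxy-3-methylbut-2-enoic acid; 5 (2Z)-2-methylpenta-2,4-dien-1-ol
Product: 9 (2Z)-2-methylpenta-2,4-dien-1-yl (2E)-4,4-dimethoxy-3-methylbut-2-enoate
Conditions: DCC, DMAP (cat.), CH2Cl2, 0 → 20 °C
Reagents that add atoms: none
Why: Steglich esterification joins the two five-carbon halves under neutral conditions that should leave both alkene geometries intact.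

Step 6
Reactants: 9 (2Z)-2-methylpenta-2,4-dien-1-yl (2E)-4,4-dimethoxy-3-methylbut-2-enoate
Product: 10 (2Z)-2-methylpenta-2,4-dien-1-yl (2E)-3-methyl-4-oxobut-2-enoate
Conditions: 10% aq. oxalic acid on SiO2, CH2Cl2, 20 °C; used at once
Reagents that add atoms: water, O
Why: mild hydrolysis of the dimethyl acetal should free the enal without cleaving the allylic ester or isomerising the diene, and immediate use limits uncatalysed cyclisation.

Step 7
Reactants: 10 (2Z)-2-methylpenta-2,4-dien-1-yl (2E)-3-methyl-4-oxobut-2-enoate
Product: 11 cis-fused lactone aldehyde (3aS,4S,7aS)-4,7a-dimethyl-3-oxo-1,3,3a,4,5,7a-hexahydro-2-benzofuran-4-carbaldehyde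
Conditions: [C24H25BNO]+ [N(SO2CF3)2]− (20 mol %; the N-protonated oxazaborolidine of (R)-α,α-diphenylprolinol and 2-methylphenylboronic acid, made in the flask from the neutral oxazaborolidine C24H24BNO and HN(SO2CF3)2), CH2Cl2, −78 → −20 °C
Reagents that add atoms: none
Why: Proposed new method: boron of the cationic oxazaborolidine binds the formyl oxygen of 10 (s-trans enal, formyl C–H···O contact to the ring oxygen), lowers the LUMO of C5=C10 and lets the tethered Z-diene add in a concerted, asynchronous [4+2] in which C4–C5 should run ahead of C1–C10. The closest known reaction types are the oxazaborolidinium-catalysed enantioselective intramolecular Diels–Alder reaction of trienals with all-carbon tethers and the thermal intramolecular Diels–Alder reaction of ester-tethered Z-dienes; combining them at a fully substituted diene terminus is the untested part. Ring A closes as the six-membered ring of the cycloadduct, and the γ-lactone closes as the five-membered ring made of the tether atoms C19, O and C6 plus C4 and C5, a fused closure with the tether on diene terminus C4 and dienophile carbon C5. C4 and C5 are set cis by the Z-diene on a three-atom tether, which can reach only the cis-fused bicycle and so turns the formyl group endo; C10 is set by the E geometry of the dienophile, which holds C6 and C9 trans and C6 and the C10 methyl cis on the new ring. The absolute sense comes from the catalyst: the phenyl group beside the bound enal covers the Re face of C10, so C1 bonds to the Si face and the (4S,5S,10S) adduct (labdane numbering) should result. The step needs enantioface selection and a catalysed rate well above the racemic background; the formyl group is the most Lewis-basic site, the ester carbonyl on the same alkene adds activation, and regiochemistry and endo/exo choice are fixed by the tether.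

Step 8
Reactants: 12 but-3-yn-2-one
Product: 13 2-ethynyl-2-methyl-1,3-dioxolane
Conditions: Me3SiOCH2CH2OSiMe3, Me3SiOTf (cat.), CH2Cl2, −78 → −20 °C
Reagents that add atoms: 1,2-bis(trimethylsilyloxy)ethane, C[Si](C)(C)OCCO[Si](C)(C)C
Why: Noyori ketalisation under aprotic silyl triflate catalysis should convert the ynone to its dioxolane without conjugate addition to the alkyne.

Step 9
Reactants: 11 cis-fused lactone aldehyde; 13 2-ethynyl-2-methyl-1,3-dioxolane
Product: 15 C9 propargylic alcohol (both C9 epimers), via lithium acetylide 14 (not isolated)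
Conditions: 13, n-BuLi, THF, −78 °C; then 11, −78 °C; AcOH quench at −78 °C
Reagents that add atoms: none
Why: 1,2-addition of a lithium acetylide to the neopentyl aldehyde should outrun attack on the hindered lactone at −78 °C; the new C9 carbinol centre forms without control and is erased in step 14.

Step 10
Reactants: 15 C9 propargylic alcohol
Product: 16 2α,3α-epoxide of 15
Conditions: mCPBA, NaHCO3, CH2Cl2, 0 °C
Reagents that add atoms: 3-chloroperoxybenzoic acid, OOC(=O)c1cccc(Cl)c1
Why: Prilezhaev epoxidation: in the half-chair with C6 and C9 equatorial the β face of C2=C3 is covered by the axial C10 methyl and the pseudo-axial C19 methylene, so the peracid, helped by hydrogen bonding to the α-side C9 hydroxyl, should add to the α face and set C2 and C3.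

Step 11
Reactants: 16 2α,3α-epoxide
Product: 17 C6 hemiketal carrying the 2-methylallyl group
Conditions: CH2=C(CH3)CH2MgCl (2.5 equiv), THF, −78 °C; aq. NH4Cl at −78 °C
Reagents that add atoms: 2-methylallylmagnesium chloride, CC(=C)C[Mg]Cl
Why: Grignard mono-addition to a γ-lactone: the first equivalent deprotonates the C9 hydroxyl, the second adds to C6 to form the C6–C7 bond, and the five-membered magnesium hemiketalate should persist at −78 °C so that no ketone is exposed to a further addition while epoxide and alkyne stay untouched.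

Step 12
Reactants: 17 C6 hemiketal
Product: 18 3α,6,9,19-tetraol (C6 and C9 epimers)
Conditions: LiBHEt3 (6 equiv), THF, 0 → 50 °C; then H2O
Reagents that add atoms: none
Why: hydride reduction with LiBHEt3 reduces the ketone released from the hemiketalate and opens the epoxide by SN2 attack at the less hindered C2 (trans-diaxial opening, Fürst–Plattner rule) to give the 3α-alcohol, leaving alkyne and ketal alone; C6 forms without reliable control and is reset in steps 21 and 22.

Step 13
Reactants: 18 tetraol
Product: 19 19-O-tert-butyldiphenylsilyl ether of 18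
Conditions: t-BuPh2SiCl (1.1 equiv), imidazole, DMF, 0 → 20 °C
Reagents that add atoms: tert-butyl(chloro)diphenylsilane, CC(C)(C)[Si](Cl)(c1ccccc1)c1ccccc1
Why: silylation with a bulky chlorosilane should pick the only primary hydroxyl (C19) over the three hindered secondary ones.

Step 14
Reactants: 19 19-O-silyl triol
Product: 20 C9 ynone
Conditions: MnO2 (excess), CH2Cl2, 20 °C
Reagents that add atoms: none
Why: MnO2 oxidises propargylic alcohols but not saturated secondary alcohols, so only C9 should be taken to the ketone and its stereocentre removed.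

Step 15
Reactants: 20 C9 ynone
Product: 21 3,6-bis-O-triethylsilyl ether of 20
Conditions: Et3SiOTf (3 equiv), 2,6-lutidine, CH2Cl2, −78 → 0 °C
Reagents that add atoms: triethylsilyl trifluoromethanesulfonate, CC[Si](CC)(CC)OS(=O)(=O)C(F)(F)F
Why: silyl triflate silylation covers the two hindered secondary hydroxyls so that no β-hydroxy ketone is exposed in the steps up to the titanium coupling.

Step 16
Reactants: 21 bis-silyl ynone
Product: 23 C8 methyl ketone, via secondary ozonide 22 (not isolated)
Conditions: O3, CH2Cl2, −78 °C (to first excess); then Me2S, −78 → 20 °C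
Reagents that add atoms: ozone, [O-][O+]=O
Why: ozonolysis with reductive work-up: the electron-rich 1,1-disubstituted alkene should react far faster than the ketone-conjugated alkyne and gives the C8 methyl ketone (C17 is its methyl).

Step 17
Reactants: 23 C8 methyl ketone
Product: 24 C8/C9 1,6-diketone
Conditions: H2 (1 atm), 10% Pd/C, EtOAc, 20 °C
Reagents that add atoms: none
Why: catalytic hydrogenation saturates the ynone triple bond to the C11–C12 ethylene unit; no other reducible group is present under these conditions.

Step 18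
Reactants: 24 C8/C9 1,6-diketone
Product: 25 silyl-protected labd-8-ene ketal
Conditions: TiCl3(DME)1.5, Zn–Cu couple, DME, reflux; 24 added over 30 h by syringe pump
Reagents that add atoms: none
Why: intramolecular McMurry coupling: low-valent titanium joins the two ketone carbons and deoxygenates the resulting pinacolate to the tetrasubstituted C8=C9 alkene, closing ring B as a six-membered ring; silyl ethers and the ketal are among the groups this reagent tolerates.

Step 19
Reactants: 25 silyl-protected labd-8-ene ketal
Product: 26 3α,6-dihydroxy-19-silyloxy-14,15-dinorlabd-8-en-13-one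
Conditions: 1 M HCl, THF, 20 °C
Reagents that add atoms: water, O
Why: dilute acid hydrolyses the dioxolane and both triethylsilyl ethers in one operation, while the tert-butyldiphenylsilyl ether and the tetrasubstituted alkene should be stable.

Step 20
Reactants: 26 keto diol
Product: 27 allyl (13E)-3α,6-dihydroxy-19-silyloxylabda-8,13-dien-15-oate
Conditions: allyl 2-(diethoxyphosphoryl)acetate (5 equiv), NaH (4.5 equiv), THF, 0 °C; then 26, 0 → 50 °C
Reagents that add atoms: allyl 2-(diethoxyphosphoryl)acetate, C=CCOC(=O)CP(=O)(OCC)OCC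
Why: Horner–Wadsworth–Emmons olefination of the methyl ketone with a preformed phosphonate anion, too weak a base to deprotonate the hydroxyls, should place the ester trans to the larger CH2 branch (13E); any Z isomer is removed by chromatography.

Step 21
Reactants: 27 allyl dienoate diol
Product: 28 allyl (13E)-19-silyloxy-3,6-dioxolabda-8,13-dien-15-oate
Conditions: Dess–Martin periodinane (3 equiv), NaHCO3, CH2Cl2, 0 → 20 °C
Reagents that add atoms: none
Why: Dess–Martin oxidation under buffered neutral conditions takes both secondary alcohols, which cannot be told apart, to ketones without moving the β,γ C8=C9 bond into conjugation; this erases the uncontrolled C6 centre.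

Step 22
Reactants: 28 3,6-diketone
Product: 29 allyl (13E)-3α,6β-dihydroxy-19-silyloxylabda-8,13-dien-15-oate
Conditions: LiBH(s-Bu)3 (3 equiv), THF, −78 °C; then H2O
Reagents that add atoms: none
Why: reduction with a bulky trialkylborohydride: at C6 the β face is blocked by the axial C10 methyl and the axial C19 methylene, so hydride enters from the α face and gives the axial 6β-alcohol; at C3 the bulky reagent takes the equatorial path and gives the axial 3α-alcohol; the β,β-disubstituted enoate should not be reduced at −78 °C.

Step 23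
Reactants: 29 3α,6β-diol
Product: 30 allyl (13E)-3α,6β-bis(3-methylbutanoyloxy)-19-silyloxylabda-8,13-dien-15-oate
Conditions: (Me2CHCH2CO)2O (excess), DMAP (2 equiv), Et3N, toluene, 80 °C
Reagents that add atoms: 3-methylbutanoic anhydride, CC(C)CC(=O)OC(=O)CC(C)C
Why: DMAP-catalysed acylation with the anhydride under forcing conditions should esterify both axial hydroxyls with retention, the primary C19 oxygen being blocked.

Step 24
Reactants: 30 bis-isovalerate allyl ester
Product: 31 (13E)-3α,6β-bis(3-methylbutanoyloxy)-19-silyloxylabda-8,13-dien-15-oic acid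
Conditions: Pd(PPh3)4 (5 mol %), morpholine, THF, 20 °C
Reagents that add atoms: none
Why: Tsuji–Trost-type allyl transfer: zerovalent palladium ionises the allyl ester and morpholine takes up the allyl group, so the acid is freed without acid or base that could touch the isovalerates.

Step 25
Reactants: 31 silyl-protected acid
Product: 32 (13E)-19-hydroxy-3α,6β-bis(3-methylbutanoyloxy)labda-8,13-dien-15-oic acid (CNP0272110.1)
Conditions: HF·pyridine, pyridine, THF, 0 → 20 °C
Reagents that add atoms: none
Why: fluoride-driven desilylation under non-basic conditions should free the C19 hydroxyl without promoting acyl migration from O6 to O19.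

**Compound list**
1 | acrolein | C=CC=O | starting material
2 | ethyl 2-[bis(2,2,2-trifluoroethoxy)phosphoryl]propanoate | CCOC(=O)C(C)P(=O)(OCC(F)(F)F)OCC(F)(F)F | starting material
3 | potassium salt of the carbanion of 2 (not isolated) | [K+].CCOC(=O)[C-](C)P(=O)(OCC(F)(F)F)OCC(F)(F)F | intermediate
4 | ethyl (2Z)-2-methylpenta-2,4-dienoate | C=C/C=C(/C)C(=O)OCC | intermediate
5 | (2Z)-2-methylpenta-2,4-dien-1-ol | C=C/C=C(/C)CO | intermediate
6 | ethyl (2E)-3-methyl-4-oxobut-2-enoate | CCOC(=O)/C=C(\C)C=O | starting material
7 | ethyl (2E)-4,4-dimethoxy-3-methylbut-2-enoate | CCOC(=O)/C=C(\C)C(OC)OC | intermediate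
8 | (2E)-4,4-dimethoxy-3-methylbut-2-enoic acid | OC(=O)/C=C(\C)C(OC)OC | intermediate
9 | (2Z)-2-methylpenta-2,4-dien-1-yl (2E)-4,4-dimethoxy-3-methylbut-2-enoate | C=C/C=C(/C)COC(=O)/C=C(\C)C(OC)OC | intermediate
10 | (2Z)-2-methylpenta-2,4-dien-1-yl (2E)-3-methyl-4-oxobut-2-enoate (key-step precursor) | C=C/C=C(/C)COC(=O)/C=C(\C)C=O | intermediate
11 | (3aS,4S,7aS)-4,7a-dimethyl-3-oxo-1,3,3a,4,5,7a-hexahydro-2-benzofuran-4-carbaldehyde; ring A cyclohexene (C2=C3) with the C19–O–C6(=O) lactone and the C10 methyl on the β face, the C4 methyl, H5 and the C10 formyl group on the α face | O=C[C@@]1(C)CC=C[C@]2(C)COC(=O)[C@H]12 | intermediate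
12 | but-3-yn-2-one | CC(=O)C#C | starting material
13 | 2-ethynyl-2-methyl-1,3-dioxolane | C#CC1(C)OCCO1 | intermediate
14 | lithium acetylide of 13 (not isolated) | [Li]C#CC1(C)OCCO1 | intermediate
15 | lactone 11 with C9 as CH(OH) bearing the 2-(2-methyl-1,3-dioxolan-2-yl)ethynyl group (C11≡C12–C13); both C9 epimers | CC1(C#CC(O)[C@@]2(C)CC=C[C@]3(C)COC(=O)[C@H]23)OCCO1 | intermediate
16 | 2α,3α-epoxide of 15 (epoxide oxygen on the face opposite the C10 methyl and the lactone) | CC1(C#CC(O)[C@@]2(C)C[C@@H]4[C@@H](O4)[C@]3(C)COC(=O)[C@H]23)OCCO1 | intermediate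
17 | hemiketal: 16 with C6 as C(OH)(CH2C(CH3)=CH2) in the five-membered C19–O–C6 ring; either configuration at C6 | CC1(C#CC(O)[C@@]2(C)C[C@@H]4[C@@H](O4)[C@]3(C)COC(O)(CC(C)=C)[C@H]23)OCCO1 | intermediate
18 | tetraol: ring A cyclohexane with 3α-OH, 4α-CH3, 4β-CH2OH, 5α-H, 10β-CH3; C5 bears CH(OH)CH2C(CH3)=CH2 and C10 bears CH(OH)C≡C–C(CH3)(OCH2CH2O); C6 and C9 epimers | CC1(C#CC(O)[C@@]2(C)CC[C@@H](O)[C@](C)(CO)[C@@H]2C(O)CC(C)=C)OCCO1 | intermediate
19 | 19-O-tert-butyldiphenylsilyl ether of 18 | CC1(C#CC(O)[C@@]2(C)CC[C@@H](O)[C@](C)(CO[Si](c3ccccc3)(c3ccccc3)C(C)(C)C)[C@@H]2C(O)CC(C)=C)OCCO1 | intermediate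
20 | ynone: 19 with C9 oxidised to the ketone conjugated to C11≡C12 | CC1(C#CC(=O)[C@@]2(C)CC[C@@H](O)[C@](C)(CO[Si](c3ccccc3)(c3ccccc3)C(C)(C)C)[C@@H]2C(O)CC(C)=C)OCCO1 | intermediate
21 | 3,6-bis-O-triethylsilyl ether of 20 | CC1(C#CC(=O)[C@@]2(C)CC[C@@H](O[Si](CC)(CC)CC)[C@](C)(CO[Si](c3ccccc3)(c3ccccc3)C(C)(C)C)[C@@H]2C(O[Si](CC)(CC)CC)CC(C)=C)OCCO1 | intermediate
22 | secondary ozonide (1,2,4-trioxolane) of the 2-methylallyl alkene of 21 (not isolated) | CC1(C#CC(=O)[C@@]2(C)CC[C@@H](O[Si](CC)(CC)CC)[C@](C)(CO[Si](c3ccccc3)(c3ccccc3)C(C)(C)C)[C@@H]2C(O[Si](CC)(CC)CC)CC3(C)OOCO3)OCCO1 | intermediate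
23 | 21 with the C7 arm ending in the C8 methyl ketone | CC1(C#CC(=O)[C@@]2(C)CC[C@@H](O[Si](CC)(CC)CC)[C@](C)(CO[Si](c3ccccc3)(c3ccccc3)C(C)(C)C)[C@@H]2C(O[Si](CC)(CC)CC)CC(C)=O)OCCO1 | intermediate
24 | 1,6-diketone: 23 with C11–C12 saturated (C8 methyl ketone and C9 ketone) | CC1(CCC(=O)[C@@]2(C)CC[C@@H](O[Si](CC)(CC)CC)[C@](C)(CO[Si](c3ccccc3)(c3ccccc3)C(C)(C)C)[C@@H]2C(O[Si](CC)(CC)CC)CC(C)=O)OCCO1 | intermediate
25 | trans-decalin with C8=C9, 3α-OSiEt3, 6-OSiEt3 (C6 epimers), 19-OSi(t-Bu)Ph2 and CH2CH2C(CH3)(OCH2CH2O) on C9 | CC1=C(CCC3(C)OCCO3)[C@@]2(C)CC[C@@H](O[Si](CC)(CC)CC)[C@](C)(CO[Si](c4ccccc4)(c4ccccc4)C(C)(C)C)[C@@H]2C(O[Si](CC)(CC)CC)C1 | intermediate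
26 | 3α,6-dihydroxy-19-(tert-butyldiphenylsilyloxy)-14,15-dinorlabd-8-en-13-one (C6 epimers) | CC1=C(CCC(C)=O)[C@@]2(C)CC[C@@H](O)[C@](C)(CO[Si](c3ccccc3)(c3ccccc3)C(C)(C)C)[C@@H]2C(O)C1 | intermediate
27 | allyl (13E)-3α,6-dihydroxy-19-(tert-butyldiphenylsilyloxy)labda-8,13-dien-15-oate (C6 epimers) | CC1=C(CC/C(C)=C/C(=O)OCC=C)[C@@]2(C)CC[C@@H](O)[C@](C)(CO[Si](c3ccccc3)(c3ccccc3)C(C)(C)C)[C@@H]2C(O)C1 | intermediate
28 | allyl (13E)-19-(tert-butyldiphenylsilyloxy)-3,6-dioxolabda-8,13-dien-15-oate | CC1=C(CC/C(C)=C/C(=O)OCC=C)[C@@]2(C)CCC(=O)[C@](C)(CO[Si](c3ccccc3)(c3ccccc3)C(C)(C)C)[C@@H]2C(=O)C1 | intermediate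
29 | allyl (13E)-3α,6β-dihydroxy-19-(tert-butyldiphenylsilyloxy)labda-8,13-dien-15-oate | CC1=C(CC/C(C)=C/C(=O)OCC=C)[C@@]2(C)CC[C@@H](O)[C@](C)(CO[Si](c3ccccc3)(c3ccccc3)C(C)(C)C)[C@@H]2[C@H](O)C1 | intermediate
30 | allyl (13E)-3α,6β-bis(3-methylbutanoyloxy)-19-(tert-butyldiphenylsilyloxy)labda-8,13-dien-15-oate | CC1=C(CC/C(C)=C/C(=O)OCC=C)[C@@]2(C)CC[C@@H](OC(=O)CC(C)C)[C@](C)(CO[Si](c3ccccc3)(c3ccccc3)C(C)(C)C)[C@@H]2[C@H](OC(=O)CC(C)C)C1 | intermediate
31 | (13E)-3α,6β-bis(3-methylbutanoyloxy)-19-(tert-butyldiphenylsilyloxy)labda-8,13-dien-15-oic acid | CC1=C(CC/C(C)=C/C(=O)O)[C@@]2(C)CC[C@@H](OC(=O)CC(C)C)[C@](C)(CO[Si](c3ccccc3)(c3ccccc3)C(C)(C)C)[C@@H]2[C@H](OC(=O)CC(C)C)C1 | intermediate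
32 | (13E)-19-hydroxy-3α,6β-bis(3-methylbutanoyloxy)labda-8,13-dien-15-oic acid (CNP0272110.1) | CC1=C(CC/C(C)=C/C(=O)O)[C@@]2(C)CC[C@@H](OC(=O)CC(C)C)[C@](C)(CO)[C@@H]2[C@H](OC(=O)CC(C)C)C1 | target

**Step count and risks**

Total steps: 25. Longest linear sequence: 22 (steps 3–7, then 9–25); steps 1–2 and step 8 are side branches.

Steps most likely to fail:

1. Step 7 (proposed new method). Turnover may be low because the ester must reach its s-cis conformer and the diene terminus C4 is fully substituted. The racemic background cycloaddition may then compete at the temperature needed, the acidic catalyst may isomerise or polymerise the Z-diene, or enantioface discrimination may be poor. Fallback, from 10 back to 11: 10 is heated in toluene with a radical inhibitor at 90–110 °C, a thermal ester-tethered Diels–Alder reaction that should give the same relative configuration as a racemate of 11 and its mirror-image adduct F1. The mixture is condensed with (1R,2R)-N,N'-dimethyl-1,2-diphenylethane-1,2-diamine over molecular sieves to give the diastereomeric aminals, the aminal of 11, F2, and the aminal of the mirror image, F3. These are separated by chromatography or crystallisation, and F2 is hydrolysed with dilute aqueous acid to return enantiopure 11.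

2. Step 18. The C9 ketone is flanked by the quaternary C10, so the coupling may stall at the titanium pinacolate or be overtaken by simple carbonyl reduction, intermolecular coupling, or loss of silyl ethers to the Lewis-acidic titanium chlorides. Fallback, from 24 back to 25: ring B is closed at the diol stage by ketyl coupling with SmI2 in THF with t-BuOH, giving the 8,9-diol F4. F4 is converted with thiophosgene and DMAP into the cyclic thionocarbonate F5, which on heating with P(OMe)3 (Corey–Winter olefination) should give 25.

3. Step 23. Acylation may stop at the 3-monoester: the 6β-hydroxyl is 1,3-diaxial to the C10 methyl and to the C19 methylene with its bulky silyl ether, and more forcing conditions put the silyl ether and the C8=C9 bond at risk. Fallback, from 29 to the target 32: the silyl ether is removed first with HF·pyridine to give the triol F6. The primary hydroxyl is capped selectively with allyl chloroformate and pyridine at −40 °C as the slim allyl carbonate F7. Acylation with the anhydride and DMAP then gives the bis-isovalerate F8, and a single treatment with Pd(PPh3)4 and morpholine removes both the allyl ester and the allyl carbonate to give 32.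

Further compounds
F1 | step 7 | mirror image of 11, formed with 11 as the racemate | O=C[C@]1(C)CC=C[C@@]2(C)COC(=O)[C@@H]12
F2 | step 7 | aminal (imidazolidine) of 11 with (1R,2R)-N,N'-dimethyl-1,2-diphenylethane-1,2-diamine | CN1[C@H](c2ccccc2)[C@@H](c2ccccc2)N(C)C1[C@@]3(C)CC=C[C@]4(C)COC(=O)[C@H]34
F3 | step 7 | aminal of F1 with the same diamine | CN1[C@H](c2ccccc2)[C@@H](c2ccccc2)N(C)C1[C@]3(C)CC=C[C@@]4(C)COC(=O)[C@@H]34
F4 | step 18 | 8,9-diol from pinacol closure of 24 (C8, C9 and C6 configurations open) | CC1(O)C(O)(CCC3(C)OCCO3)[C@@]2(C)CC[C@@H](O[Si](CC)(CC)CC)[C@](C)(CO[Si](c4ccccc4)(c4ccccc4)C(C)(C)C)[C@@H]2C(O[Si](CC)(CC)CC)C1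
F5 | step 18 | cyclic 8,9-thionocarbonate of F4 | CC12OC(=S)OC1(CCC3(C)OCCO3)[C@@]4(C)CC[C@@H](O[Si](CC)(CC)CC)[C@](C)(CO[Si](c5ccccc5)(c5ccccc5)C(C)(C)C)[C@@H]4C(O[Si](CC)(CC)CC)C2
F6 | step 23 | allyl (13E)-3α,6β,19-trihydroxylabda-8,13-dien-15-oate | CC1=C(CC/C(C)=C/C(=O)OCC=C)[C@@]2(C)CC[C@@H](O)[C@](C)(CO)[C@@H]2[C@H](O)C1
F7 | step 23 | 19-O-allyloxycarbonyl derivative of F6 | CC1=C(CC/C(C)=C/C(=O)OCC=C)[C@@]2(C)CC[C@@H](O)[C@](C)(COC(=O)OCC=C)[C@@H]2[C@H](O)C1
F8 | step 23 | 3α,6β-bis(3-methylbutanoate) of F7 | CC1=C(CC/C(C)=C/C(=O)OCC=C)[C@@]2(C)CC[C@@H](OC(=O)CC(C)C)[C@](C)(COC(=O)OCC=C)[C@@H]2[C@H](OC(=O)CC(C)C)C1
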